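# Proposed synthesis of 2,3,6-tribromo-4-(hydroxymethyl)phenol (12) from para-cresol

## The problem

Target 12 is a benzene ring with five substituents: hydroxyl on C1, bromine on C2, C3 and C6, the hydroxymethyl carbon C7 on C4, and the only ring hydrogen on C5 (this numbering is used throughout). There is one ring, a one-carbon side chain and no stereocenter, so nothing has to be controlled in three dimensions and the whole difficulty lies in placing the substituents. C2 and C6 are ortho to the hydroxyl and take bromine readily, but C3 is meta to oxygen, and electrophilic bromination of a free 4-substituted phenol does not go there. The functional groups narrow the methods. Three aryl C–Br bonds exclude dissolving metals, catalytic hydrogenation and reagents that exchange halogen for metal. The para-hydroxybenzyl alcohol ionises under acid or base to a quinone methide that etherifies or oligomerises, so it should be unveiled last. C7 is therefore best carried as the methyl group of para-cresol 1 and oxidised late. The key step is possible because C3 is the neighbour of C4, the carbon para to oxygen: once C2 and C6 are filled, C4 is the only oxygen-activated position left and accepts bromine ipso, giving a cross-conjugated dienone with Br and CH3 on an sp3 C4. That dienone has a mirror plane through C1 and C4, so a 1,2-shift of the C4 bromine to either neighbour gives the same 3-bromophenol.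

## Retrosynthesis

**12 to 9 (C7–O and the phenolic O–acyl bond).** The fragile para-hydroxybenzyl alcohol is traced back to benzylic bromide 9, whose phenol is masked as an acetate. A C4–C7 cut would instead lead to a tribromophenol without the para carbon, which has the same meta-bromine problem but lacks the para substituent that solves it. The C7–O cut keeps C7 as a methyl group until late. Precursor 9 has neither a free phenol nor an alcohol. The forward reaction is one treatment with aqueous base that removes the acetate and replaces bromide by hydroxyl, through phenol 10 and quinone methide 11, and it must let the aqueous medium, not the product, capture 11.

**9 to 8 (C7–Br).** The benzylic bromine is removed to give tolyl acetate 8. The C7 hydrogens are the only ones that give a stabilised radical and the C5 hydrogen is inert to bromine atoms, so a radical chain bromination has one possible site. The phenol must be masked for this: free phenol 7 would be attacked ipso at C4 by an electrophilic bromine source and would quench the chain. The forward reaction has only to stop at the monobromide.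

**8 to 7 (O–acyl).** Removing the acetyl group gives 2,3,6-tribromo-4-methylphenol 7. Acetate is chosen over an ether or silyl group because it survives the radical step and is removed in the same operation that hydrolyses the bromide, so no separate deprotection is needed.

**7 to 4 (C3–Br, the key disconnection).** The C3–Br bond is cut and the bromine is returned to C4, giving 2,4,6-tribromo-4-methylcyclohexa-2,5-dien-1-one 4. The neighbouring options are to switch off the directing power of oxygen and brominate under the influence of the methyl group, or to go through nitration, reduction and diazotisation. Each costs several steps, whereas the shift costs one and uses no reagent beyond a strong acid. Precursor 4 is symmetric, carries all three bromines and comes from 1 in one operation. The forward reaction needs a medium acidic enough to protonate 4 to cation 5, free of base so that no C7 proton is taken, and non-nucleophilic so that positive bromine is not stripped. Migration then gives cation 6 and, by proton loss, 7.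

**4 to 1 and 2 (C2–Br, C6–Br, C4–Br).** All three carbons are ortho or para to oxygen, so 4 goes back to para-cresol 1 and three equivalents of bromine 2. The order is set by reactivity: ortho substitution first (2,6-dibromo-4-methylphenol 3), then ipso attack at the substituted para carbon. The forward reaction needs a buffer that removes the acid formed, because acid reverses the ipso step.

## Roads not taken

**Alternative 1: Diels–Alder benzannulation.** The ring is cut at C2–C3 and C4–C5. C1, C2, C6 and C5 would come from the diene carbons of 3,5-dibromo-4-methoxy-2-pyrone A2, and C3 and C4 from the alkyne carbons of methyl 3-bromopropiolate A3. A thermal cycloaddition would give a bridged lactone that aromatises by retro-cycloaddition loss of its O–C(=O) bridge to methyl 2,3,5-tribromo-4-methoxybenzoate A1. Ester reduction and cleavage of the aryl methyl ether would finish.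
- Merits: every substituent is fixed by the connectivity of the partners, so the meta bromine is never a selectivity question. The polarity match of a 2-alkoxydiene with an ynoate (methoxy ends up para to the ester) favours the needed orientation.
- Weak points: both partners have to be made, and A3 is an unstable, lachrymatory haloalkyne. A2 is a fully substituted, electron-poor diene facing an electron-poor alkyne, so forcing temperatures are expected. The new C2–C3 bond joins two bromine-bearing carbons. Two further steps follow, one a Lewis-acid ether cleavage next to a benzylic C–O group.
- Comparison: in certainty of the substitution pattern this road is better than the chosen plan, which depends on a migration outrunning bromine loss. The chosen plan offers a commodity starting material, no construction of a ring that can be bought with the right carbon and oxygen pattern, fewer steps, and a key step whose regiochemistry is degenerate.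

**Alternative 2: late phenol oxygen by magnesiation.** The C1–O bond is cut. The oxygen would be introduced last on triisopropyl[(2,3,5-tribromophenyl)methoxy]silane A5, whose C–H between two bromines (C1 of the target) is the most acidic on the ring. A hindered magnesium amide base (as its lithium chloride complex) would metalate there, a borate ester would trap the arylmagnesium, and alkaline peroxide would turn C–B into C–O, giving 2,3,6-tribromo-4-[(triisopropylsilyloxy)methyl]phenol A4. Fluoride would then release 12.
- Merits: all three bromines are in place before the key step, the metalation site is defined by two flanking halogens, and the conditions are mild. The side chain is already at the alcohol oxidation level, so no benzylic oxidation is needed.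
- Weak points: the arylmagnesium has bromine on both ortho carbons and can eliminate to an aryne if it warms. The other ring hydrogen of A5 (C5 of the target) is a competing site. Above all, the core of A5 is not a commodity. Its pattern again contains a bromine that simple bromination of a benzylic alcohol or benzoic acid does not place, so diazonium chemistry and a carboxyl reduction would precede the key step.
- Comparison: in mildness of the key step and simplicity of the endgame (one desilylation against three steps of side-chain work here) this road is better. The chosen plan offers a shorter sequence from 1 and 2 with no cryogenic organometallic operations, at the price of a labile dienone and a superacid.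

**Alternative 3: anodic oxidation of the methyl group.** This is a different way to oxidise C7, not a different way to place the bromines: it starts from the same phenol 7 and cuts C7–O. Anodic two-electron oxidation of 7 in an acetate-buffered acidic electrolyte would give quinone methide 11, to which acetate adds at C7 to give (2,3,5-tribromo-4-hydroxyphenyl)methyl acetate A6. Hydrolysis of A6 would give 12.
- Merits: two steps from 7 instead of three, no protecting group, no radical bromination and no benzylic bromide.
- Weak points: 7 is an electron-poor phenol with a high oxidation potential. At such potentials the oxidised phenol can also be attacked at bromine-bearing carbons or couple. A6 is a phenol of similar potential and can be oxidised further. Clean anodic side-chain acetoxylation is best supported for electron-rich, hindered para-cresols. Hydrolysis of A6 passes through 11 again, so the quinone methide problem of the last step remains.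
- Comparison: in step count this endgame is better than steps 3 to 5. The chosen plan offers a radical bromination whose extent is set by the weighed amount of reagent and whose only possible site is C7, and it needs no electrolysis cell. If the electrolysis proved clean, it could replace the endgame without touching the key disconnection.

Key step: step 2

Remark on the chemistry: cations 5 and 6 are written as triflate salts, and 6 is racemic at its transient sp3 C3, which is lost on deprotonation. Compound 3 is not isolated in step 1 but can be isolated by stopping at two equivalents of bromine; some fallbacks use this.

## Route

Step 1
Reactants: 1 para-cresol (4-methylphenol); 2 bromine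
Product: 4 2,4,6-tribromo-4-methylcyclohexa-2,5-dien-1-one, via 2,6-dibromo-4-methylphenol 3 (not isolated)
Conditions: Br2 (3.05 equiv), NaOAc (3.5 equiv), AcOH/H2O 4:1, 10–15 °C, dark; then ice-water, filter, dry cold in vacuo, use at once
Reagents that add atoms: bromine 2, BrBr
Why: Electrophilic aromatic bromination followed by ipso bromination: the hydroxyl directs the first two equivalents to C2 and C6 (3), after which C4 is the only oxygen-activated carbon left and takes the third bromine, the way fully ortho/para-substituted phenols give 4-bromo dienones. Acetate removes the HBr that would reverse the ipso step or isomerise the product, and the poorly soluble dienone should leave solution as it forms; C4 carries two identical ring arms and is not a stereocenter.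

Step 2
Reactants: 4 2,4,6-tribromo-4-methylcyclohexa-2,5-dien-1-one
Product: 7 2,3,6-tribromo-4-methylphenol, via O-protonated dienone 5 (not isolated), via 3-bromoarenium ion 6 (not isolated)
Conditions: CF3SO3H (neat, excess), 4 added in portions at 0 °C, then rt, dark; poured onto ice, aq. NaHSO3 wash
Reagents that add atoms: none
Why: CF3SO3H protonates the carbonyl oxygen of 4 to give hydroxyarenium ion 5, the sigma complex of ipso attack on 3, with Br and CH3 on sp3 C4. Bromine then moves from C4 to the adjacent C3 through a bridged, bromonium-like transition state to give arenium ion 6, whose charge rests largely on the methyl-bearing C4, and loss of the C3 proton restores the aromatic ring and makes the sequence irreversible. The closest known reaction type is the acid-promoted dienone–phenol rearrangement of 4-bromo-4-alkylcyclohexa-2,5-dienones to 3-bromophenols by 1,2-bromine shift, which is established for this substrate class. No ring is closed and no stereocenter is created; the one new bond is C3–Br. The step needs nuclear bromine migration to win over methyl migration, over loss of a C7 proton (which leads through quinone methide 11 to side-chain bromide) and over release of positive bromine. The high bridging ability of bromine secures the first, the absence of any base in the superacid the second, and the non-nucleophilic triflate medium, which offers no acceptor for positive bromine, the third. Site selectivity is not in question, because the mirror plane of 4 through C1 and C4 makes C3 and C5 equivalent, and even bromine that is released can re-enter 3 only at these two carbons.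

Step 3
Reactants: 7 2,3,6-tribromo-4-methylphenol
Product: 8 2,3,6-tribromo-4-methylphenyl acetate
Conditions: Ac2O, pyridine, DMAP (cat.), CH2Cl2, rt
Reagents that add atoms: acetic anhydride, CC(=O)OC(C)=O
Why: Nucleophile-catalysed O-acylation; the acidic 2,6-dibromophenol is acylated despite its two ortho bromines. The acetate removes the electron-rich phenol that would be brominated ipso at C4 or would quench the radical chain in the next step.

Step 4
Reactants: 8 2,3,6-tribromo-4-methylphenyl acetate
Product: 9 2,3,6-tribromo-4-(bromomethyl)phenyl acetate
Conditions: NBS (1.05 equiv), AIBN (cat.), PhCF3, 85 °C
Reagents that add atoms: N-bromosuccinimide, O=C1CCC(=O)N1Br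
Why: Wohl–Ziegler benzylic bromination: a bromine atom abstracts hydrogen from C7, the only position that gives a stabilised radical, and the benzylic radical takes bromine from the low concentration of Br2 that NBS maintains. One equivalent of reagent and the deactivating effect of the first bromine should hold the reaction at the monobromide.

Step 5
Reactants: 9 2,3,6-tribromo-4-(bromomethyl)phenyl acetate
Product: 12 2,3,6-tribromo-4-(hydroxymethyl)phenol, via 2,3,6-tribromo-4-(bromomethyl)phenol 10 (not isolated), via quinone methide 11 (not isolated)
Conditions: LiOH (3 equiv), THF/H2O 1:1, 0.02 M, 0 °C to rt; then aq. NaH2PO4 to pH 5
Reagents that add atoms: water, O; lithium hydroxide, [Li+].[OH-] (hydroxide and water exchange, either delivers the C7 oxygen)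
Why: Saponification of the activated aryl acetate frees the phenoxide of 10, which expels bromide by 1,6-elimination to quinone methide 11; water or hydroxide adds at the exocyclic C7 and restores the aromatic ring, the established solvolysis path of 4-hydroxybenzyl halides. High dilution and the low nucleophilicity of the hindered 2,6-dibromophenoxide should keep 11 from being captured by product.

## Compound list

1 | para-cresol (4-methylphenol) | Cc1ccc(O)cc1 | starting material
2 | bromine | BrBr | starting material
3 | 2,6-dibromo-4-methylphenol | Cc1cc(Br)c(O)c(Br)c1 | intermediate (not isolated)
4 | 2,4,6-tribromo-4-methylcyclohexa-2,5-dien-1-one | CC1(Br)C=C(Br)C(=O)C(Br)=C1 | intermediate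
5 | O-protonated 4 (hydroxyarenium ion with Br and CH3 on sp3 C4), triflate salt | CC1(Br)C=C(Br)C(=[OH+])C(Br)=C1.[O-]S(=O)(=O)C(F)(F)F | intermediate (not isolated)
6 | 3-bromoarenium ion (H and Br on sp3 C3, OH on C1, Br on C2 and C6, CH3 on cationic C4; racemic, transient), triflate salt | C[C+]1C=C(Br)C(O)=C(Br)C1Br.[O-]S(=O)(=O)C(F)(F)F | intermediate (not isolated)
7 | 2,3,6-tribromo-4-methylphenol | Cc1cc(Br)c(O)c(Br)c1Br | intermediate
8 | 2,3,6-tribromo-4-methylphenyl acetate | CC(=O)Oc1c(Br)cc(C)c(Br)c1Br | intermediate
9 | 2,3,6-tribromo-4-(bromomethyl)phenyl acetate | CC(=O)Oc1c(Br)cc(CBr)c(Br)c1Br | intermediate
10 | 2,3,6-tribromo-4-(bromomethyl)phenol | BrCc1cc(Br)c(O)c(Br)c1Br | intermediate (not isolated)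
11 | 2,3,6-tribromo-4-methylidenecyclohexa-2,5-dien-1-one (quinone methide) | C=C1C=C(Br)C(=O)C(Br)=C1Br | intermediate (not isolated)
12 | 2,3,6-tribromo-4-(hydroxymethyl)phenol | OCc1cc(Br)c(O)c(Br)c1Br | target

## Step count and risk assessment

Total steps: 5. Longest linear sequence: 5 steps, from para-cresol 1.

**Step 2 (key step).**
- Risk: cation 5 may lose positive bromine instead of shifting it, with intermolecular transfer, so that part of the material returns to the dibromo stage while another part is brominated twice. The C4–Br bond of 5 is weak and nothing holds the bromine in the molecule except the speed of the shift. A second risk is loss of a C7 proton during a quench that is not cold enough, which leads to side-chain bromination.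
- Fallback: give up the shift and place the C3 bromine by ordinary electrophilic substitution on a ring whose oxygen has been deactivated. The fallback sets out from 3, isolated by stopping step 1 at two equivalents of bromine. MsCl and Et3N in CH2Cl2 convert it into 2,6-dibromo-4-methylphenyl methanesulfonate F1. With the oxygen lone pairs engaged by the sulfonyl group, the methyl group and both bromines direct to the only open ring carbons, the equivalent C3 and C5. One equivalent of NBS in concentrated H2SO4 should then give 2,3,6-tribromo-4-methylphenyl methanesulfonate F2. NaOH in aqueous methanol at reflux cleaves the sulfonate, and the route is rejoined at 7.

**Step 1.**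
- Risk: the ipso bromination may reverse, or 4 may isomerise during isolation and drying. The C4–Br bond of the dienone is labile to light, heat, acid and bromide, which return it to the phenol or start elimination towards side-chain products.
- Fallback: do not isolate a dienone. The fallback sets out from 3, a stable crystalline phenol isolated after two equivalents of bromine. It is treated with one equivalent of NBS in CF3SO3H, so that ipso attack of the protonated N-bromoimide at C4 generates cation 5 directly in the medium in which it rearranges. The route is rejoined at 7, and no new compound is made.

**Step 4.**
- Risk: over-bromination to the geminal dibromide while starting material remains. The second hydrogen abstraction is only moderately slower than the first, and the three species would be hard to separate.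
- Fallback: change from radical to ionic side-chain bromination on the free phenol. The fallback sets out from 7, omitting step 3, which is treated with one equivalent of bromine 2 in acetic acid at 40–60 °C. Ipso attack at C4 gives 2,3,4,6-tetrabromo-4-methylcyclohexa-2,5-dien-1-one F3. In this weakly acidic medium F3 loses HBr across C4 and C7 to give quinone methide 11, and 1,6-addition of HBr gives benzylic bromide 10, the usual fate of 4-bromo-4-methyl dienones outside superacid. The route is rejoined at 10, which is solvolysed to 12 in aqueous acetone with NaHCO3, as in the second half of step 5.

**Step 5.**
- Risk: quinone methide 11 may be captured by the phenoxide or alkoxide of the product instead of by water, giving benzyl ethers and oligomers, because every molecule of 12 formed is itself a nucleophile.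
- Fallback: avoid making a quinone methide from a benzylic leaving group by introducing the oxygen at the aldehyde level and finishing with a hydride reduction. The fallback sets out from 9, which is oxidised with N-methylmorpholine N-oxide in MeCN (a Kornblum-type oxidation of the benzylic bromide) to 2,3,6-tribromo-4-formylphenyl acetate F4. NaBH4 in aqueous NaOH/THF at 0 °C then removes the acetate, giving the phenoxide of 2,3,5-tribromo-4-hydroxybenzaldehyde F5, and reduces the formyl group, as in the familiar reduction of 4-hydroxybenzaldehydes under basic conditions. Careful acidification returns the route at 12. Hydroxide is a poor leaving group, so the reduced product should not ionise to 11 under these conditions.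

## Further compounds

F1 | step 2 | 2,6-dibromo-4-methylphenyl methanesulfonate | Cc1cc(Br)c(OS(C)(=O)=O)c(Br)c1
F2 | step 2 | 2,3,6-tribromo-4-methylphenyl methanesulfonate | Cc1cc(Br)c(OS(C)(=O)=O)c(Br)c1Br
F0 | step 1 | none | none
F3 | step 4 | 2,3,4,6-tetrabromo-4-methylcyclohexa-2,5-dien-1-one | CC1(Br)C=C(Br)C(=O)C(Br)=C1Br
F4 | step 5 | 2,3,6-tribromo-4-formylphenyl acetate | CC(=O)Oc1c(Br)cc(C=O)c(Br)c1Br
F5 | step 5 | 2,3,5-tribromo-4-hydroxybenzaldehyde | O=Cc1cc(Br)c(O)c(Br)c1Br
A1 | alternative 1 | methyl 2,3,5-tribromo-4-methoxybenzoate | COC(=O)c1cc(Br)c(OC)c(Br)c1Br
A2 | alternative 1 | 3,5-dibromo-4-methoxy-2H-pyran-2-one | COC1=C(Br)C(=O)OC=C1Br
A3 | alternative 1 | methyl 3-bromopropiolate (methyl 3-bromoprop-2-ynoate) | COC(=O)C#CBr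
A4 | alternative 2 | 2,3,6-tribromo-4-[(triisopropylsilyloxy)methyl]phenol | CC(C)[Si](C(C)C)(C(C)C)OCc1cc(Br)c(O)c(Br)c1Br
A5 | alternative 2 | triisopropyl[(2,3,5-tribromophenyl)methoxy]silane | CC(C)[Si](C(C)C)(C(C)C)OCc1cc(Br)cc(Br)c1Br
A6 | alternative 3 | (2,3,5-tribromo-4-hydroxyphenyl)methyl acetate | CC(=O)OCc1cc(Br)c(O)c(Br)c1Br
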